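**Plan**

Numbering used: dioxane O1–O2–C3(CH2CO2H)–C4(Et)–C5H2–C6(Et, chain C7–C14).

1. Retrosynthesis cuts, in this order: the ester; C8–CH3 and C8–C9 (two Negishi couplings on a C7=C8Cl2 unit); C7=C8 (dichloromethylenation of a C7 aldehyde); C3–CH2CO2Me together with a temporary C3–O–C7 bridge; then C5–C6 and O2–C3 in one operation.
2. That operation is a strain-release, polarity-reversed [3+3] annulation. C3–C4–C5 is carried as a trans-cyclopropyl ether (a homoenol ether: C5 nucleophilic, C3 a latent oxocarbenium carbon). Its oxygen is tied through C7H2 to C6, which is carried as a silylperoxy ketal (peroxycarbenium precursor).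
3. Forward: a temporary tetrahydropyran ring (O, C3, C4, C5, C6, C7) closes first and the 1,2-dioxane ring second, giving a 2,3,5-trioxabicyclo[2.2.2]octane. The ether bridge is then opened at C3 by a ketene acetal, C7 is oxidised, and the chain is joined.
4. Stereochemistry: C4 comes from (S)-1,2-epoxybutane (inversion in the cyclopropane closure). C6 is set by 1,3-induction from C4 in the tether-enforced chair transition state. C3 is set by axial attack on the dioxanyl cation, and C10 by Evans alkylation.
5. The C7=C8 geometry comes from a trans-selective and then a retentive Negishi coupling; C11=C12 comes from (E)-hex-3-enoic acid.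

Key step: step 8

Remark: 2-(bromomethyl)but-1-ene (8) is taken as a purchasable reagent, and the trans isomer of the cyclopropane series (6, 7, 10) is assumed separable from any minor cis isomer by chromatography.

**Route**

Step 1
Reactants: 1 (S)-1,2-epoxybutane; 2 bis(4,4,5,5-tetramethyl-1,3,2-dioxaborolan-2-yl)methane
Product: 4 (3S)-1,1-bis(4,4,5,5-tetramethyl-1,3,2-dioxaborolan-2-yl)pentan-3-ol, via lithiated diborylmethane 3 (not isolated)
Conditions: lithium 2,2,6,6-tetramethylpiperidide (from the amine and n-BuLi), THF, 0 °C; then 1, 0 °C to rt; aq NH4Cl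
Reagents that add atoms: none
Why: The boron-stabilised carbanion should open the terminal epoxide at its CH2 carbon (SN2 epoxide opening by an α-boryl carbanion), so the stereocentre of 1 is not touched.

Step 2
Reactants: 4 (3S)-1,1-bis(4,4,5,5-tetramethyl-1,3,2-dioxaborolan-2-yl)pentan-3-ol
Product: 5 (3S)-1,1-bis(4,4,5,5-tetramethyl-1,3,2-dioxaborolan-2-yl)pentan-3-yl methanesulfonate
Conditions: MsCl, Et3N, CH2Cl2, 0 °C
Reagents that add atoms: methanesulfonyl chloride, CS(=O)(=O)Cl
Why: Routine O-sulfonylation of a secondary alcohol, with retention because the C–O bond is not broken.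

Step 3
Reactants: 5 (3S)-1,1-bis(4,4,5,5-tetramethyl-1,3,2-dioxaborolan-2-yl)pentan-3-yl methanesulfonate
Product: 6 2-[(1R,2R)-2-ethylcyclopropyl]-4,4,5,5-tetramethyl-1,3,2-dioxaborolane
Conditions: KOt-Bu, THF, 0 °C to rt
Reagents that add atoms: none
Why: tert-Butoxide adds to one boron and the α-boryl carbanion so released should displace the mesylate in a 3-exo-tet closure with inversion (alkoxide-promoted deborylative alkylation), which makes the ethyl-bearing carbon R; the trans isomer is expected to predominate because the boryl and ethyl groups avoid each other in the closure.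

Step 4
Reactants: 6 2-[(1R,2R)-2-ethylcyclopropyl]-4,4,5,5-tetramethyl-1,3,2-dioxaborolane
Product: 7 (1R,2R)-2-ethylcyclopropan-1-ol
Conditions: H2O2 (30% aq), KHCO3, THF/H2O, 0 °C; product kept as a dried ethereal solution
Reagents that add atoms: hydrogen peroxide, OO
Why: Oxidation of the C–B bond (boronate oxidation with 1,2-migration) proceeds with retention, and the buffered medium should spare the base-sensitive cyclopropanol.

Step 5
Reactants: 7 (1R,2R)-2-ethylcyclopropan-1-ol; 8 2-(bromomethyl)but-1-ene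
Product: 10 (1R,2R)-1-ethyl-2-[(2-methylidenebutyl)oxy]cyclopropane, via sodium cyclopropanolate 9 (not isolated)
Conditions: NaH, THF, 0 °C; then 8, Bu4NI (cat.), 0 °C to rt
Reagents that add atoms: none
Why: Williamson etherification with a reactive allylic bromide should outrun ring opening of the cyclopropanolate at 0 °C and touches no stereocentre.

Step 6
Reactants: 10 (1R,2R)-1-ethyl-2-[(2-methylidenebutyl)oxy]cyclopropane
Product: 12 1-{[(1R,2R)-2-ethylcyclopropyl]oxy}-2-methoxybutan-2-yl hydroperoxide, via carbonyl oxide 11 (not isolated)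
Conditions: O3, CH2Cl2/MeOH (4:1), −78 °C; N2 purge; no reductive work-up
Reagents that add atoms: ozone, [O-][O+]=O; methanol, CO
Why: Ozonolysis of a 1,1-disubstituted alkene in methanol should give the substituted carbonyl oxide, which methanol traps as the hydroperoxy ketal (both epimers at the ketal carbon, which is planarised later); the cyclopropyl ether is inert to ozone.

Step 7
Reactants: 12 1-{[(1R,2R)-2-ethylcyclopropyl]oxy}-2-methoxybutan-2-yl hydroperoxide
Product: 13 triethyl[(1-{[(1R,2R)-2-ethylcyclopropyl]oxy}-2-methoxybutan-2-yl)peroxy]silane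
Conditions: Et3SiCl, imidazole, DMF, 0 °C
Reagents that add atoms: chlorotriethylsilane, CC[Si](Cl)(CC)CC
Why: O-silylation of the hydroperoxide caps the acidic OOH and installs the electrofuge that the ring closure of the next step expels.

Step 8
Reactants: 13 triethyl[(1-{[(1R,2R)-2-ethylcyclopropyl]oxy}-2-methoxybutan-2-yl)peroxy]silane
Product: 16 (1R,4S,8R)-1,8-diethyl-2,3,5-trioxabicyclo[2.2.2]octane, via silylperoxycarbenium ion 14 (not isolated), via tetrahydropyranyl oxocarbenium ion 15 (not isolated)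
Conditions: Et3SiOTf (0.2 equiv), 2,6-di-tert-butyl-4-methylpyridine (0.3 equiv), CH2Cl2 (0.01 M), −78 to −40 °C; Et3N quench
Reagents that add atoms: none
Why: Proposed new method: the silyl triflate abstracts methoxide from 13 to give the silylperoxycarbenium ion 14, whose carbon (C6) is attacked within the molecule by the unsubstituted CH2 corner (C5) of the trans-cyclopropyl ether acting as a homoenol ether, with cleavage of the strained C3–C5 bond to the ring oxocarbenium ion 15, which the neighbouring silylperoxy oxygen captures at C3 with loss of Et3Si+ (the chain carrier), so that the C5–C6 and O2–C3 bonds of the 1,2-dioxane form in one operation. The closest known reaction types are the Lewis-acid coupling of cyclopropyl ethers and silyl ethers as homoenol equivalents with tethered oxocarbenium ions (cyclopropane-fragmentation Prins-type cyclisations to oxepanes and cycloheptanones) and the [3+2] annulation of triethylsilylperoxycarbenium ions with alkenes to 1,2-dioxolanes; here the homoenol ether is offered to a peroxycarbenium ion, which makes the process a formal [3+3] annulation driven by release of cyclopropane strain. The temporary tetrahydropyran ring closes by attack of the cyclopropane σ bond on the exocyclic C=O+ of 14 (6-exo-trig at the electrophile, the breaking C3–C5 bond lying inside the new ring), and the 1,2-dioxane ring closes by 6-exo-trig attack of the peroxy oxygen on the C3=O+ of 15, which necessarily gives the [2.2.2] bicycle. The quaternary centre C6 is set relative to the existing C4 centre in a chair-like transition state of the first closure in which the trans-cyclopropane holds the C4 ethyl group pseudo-equatorial and the C6 ethyl group takes the equatorial site, leaving the smaller, electron-poor peroxycarbenium oxygen axial and gauche to the ring oxygen; the acetal centre C3 has no choice once C6 is set, because the peroxide bridge can span only one face. The step needs attack through C5 and not C4 (electrophiles open 2-alkylcyclopropanol derivatives at the CH2 carbon, and C4 attack would join a quaternary to a tertiary carbon), loss of methoxide and not of the silylperoxy group, and cyclisation faster than Criegee-type migration, which the six-membered intramolecular closure at low temperature and high dilution should secure.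

Step 9
Reactants: 16 (1R,4S,8R)-1,8-diethyl-2,3,5-trioxabicyclo[2.2.2]octane; 17 tert-butyl[(1-methoxyethenyl)oxy]dimethylsilane
Product: 20 methyl 2-[(3R,4R,6R)-4,6-diethyl-6-(hydroxymethyl)-1,2-dioxan-3-yl]acetate, via 1,2-dioxan-3-ylium ion 18 (not isolated), via silyl ether 19 (not isolated)
Conditions: t-BuMe2SiOTf (0.2 equiv), CH2Cl2, −78 °C; then 1% HCl in MeOH, 0 °C
Reagents that add atoms: none
Why: The silyl triflate should activate the more basic ether oxygen of the bicyclic peroxyacetal, the bridge opens to the peroxycarbenium ion 18, and the ketene acetal adds along the axial trajectory of the half-chair that keeps the C4 ethyl group pseudo-equatorial (Lewis-acid substitution of a cyclic peroxyacetal by a silyl ketene acetal, a Mukaiyama-type addition), which places CH2CO2Me cis to the C4 ethyl group (3R) and frees the C7 oxygen as the silyl ether 19 that the acidic methanol cleaves.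

Step 10
Reactants: 20 methyl 2-[(3R,4R,6R)-4,6-diethyl-6-(hydroxymethyl)-1,2-dioxan-3-yl]acetate
Product: 21 methyl 2-[(3R,4R,6R)-4,6-diethyl-6-formyl-1,2-dioxan-3-yl]acetate
Conditions: Dess–Martin periodinane, NaHCO3, CH2Cl2, 0 °C to rt
Reagents that add atoms: none
Why: Dess–Martin oxidation of the primary alcohol is neutral enough for the peroxide and the β-peroxy ester, and the aldehyde cannot enolise because C6 is quaternary.

Step 11
Reactants: 21 methyl 2-[(3R,4R,6R)-4,6-diethyl-6-formyl-1,2-dioxan-3-yl]acetate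
Product: 22 methyl 2-[(3R,4R,6R)-6-(2,2-dichloroethenyl)-4,6-diethyl-1,2-dioxan-3-yl]acetate
Conditions: PPh3, BrCCl3, MeCN, 0 °C to rt
Reagents that add atoms: bromotrichloromethane, ClC(Cl)(Cl)Br
Why: Wittig-type dichloromethylenation (Ramirez olefination with Ph3P=CCl2) is base-free, and a dialkyl peroxide should survive PPh3 at room temperature.

Step 12
Reactants: 23 (E)-hex-3-enoic acid; 24 (4S)-4-benzyl-1,3-oxazolidin-2-one
Product: 26 (4S)-4-benzyl-3-[(3E)-hex-3-enoyl]-1,3-oxazolidin-2-one, via mixed pivalic anhydride 25 (not isolated)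
Conditions: t-BuCOCl, Et3N, THF, −20 °C; then 24, LiCl, −20 °C to rt
Reagents that add atoms: none
Why: N-Acylation of the auxiliary through the mixed anhydride under LiCl/Et3N is mild enough to keep the β,γ-alkene out of conjugation.

Step 13
Reactants: 26 (4S)-4-benzyl-3-[(3E)-hex-3-enoyl]-1,3-oxazolidin-2-one
Product: 28 (4S)-4-benzyl-3-[(2S,3E)-2-ethylhex-3-enoyl]-1,3-oxazolidin-2-one, via sodium Z-enolate 27 (not isolated)
Conditions: NaN(SiMe3)2, THF, −78 °C; then EtOTf, −78 to −40 °C
Reagents that add atoms: ethyl trifluoromethanesulfonate, CCOS(=O)(=O)C(F)(F)F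
Why: Evans alkylation: the chelated Z-enolate is ethylated at the α-carbon on the face away from the benzyl group, which gives the (2S) centre (later C10) and keeps the (E)-β,γ-alkene.

Step 14
Reactants: 28 (4S)-4-benzyl-3-[(2S,3E)-2-ethylhex-3-enoyl]-1,3-oxazolidin-2-one
Product: 29 (2S,3E)-2-ethylhex-3-en-1-ol
Conditions: LiBH4, MeOH (1 equiv), Et2O, 0 °C
Reagents that add atoms: none
Why: Reductive removal of the auxiliary with LiBH4 gives the primary alcohol without epimerising the α-centre.

Step 15
Reactants: 29 (2S,3E)-2-ethylhex-3-en-1-ol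
Product: 30 (2S,3E)-2-ethyl-1-iodohex-3-ene
Conditions: I2, PPh3, imidazole, CH2Cl2, 0 °C
Reagents that add atoms: iodine, II
Why: Appel-type iodination acts on the primary carbon only, so the neighbouring stereocentre and the alkene are untouched.

Step 16
Reactants: 22 methyl 2-[(3R,4R,6R)-6-(2,2-dichloroethenyl)-4,6-diethyl-1,2-dioxan-3-yl]acetate; 30 (2S,3E)-2-ethyl-1-iodohex-3-ene
Product: 32 methyl 2-[(3R,4R,6R)-6-[(1Z,4R,5E)-2-chloro-4-ethylocta-1,5-dien-1-yl]-4,6-diethyl-1,2-dioxan-3-yl]acetate, via alkylzinc iodide 31 (not isolated)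
Conditions: 30, Zn dust (activated with BrCH2CH2Br and Me3SiCl), DMF, rt; then 22, PdCl2(DPEphos) (5 mol %), THF/DMF, rt
Reagents that add atoms: none
Why: Negishi coupling in its trans-selective monoalkylation mode for 1,1-dichloroalkenes: palladium should insert into the C–Cl bond trans to the bulky dioxanyl group, so the chain enters trans to C6, and the alkylzinc tolerates the ester.

Step 17
Reactants: 32 methyl 2-[(3R,4R,6R)-6-[(1Z,4R,5E)-2-chloro-4-ethylocta-1,5-dien-1-yl]-4,6-diethyl-1,2-dioxan-3-yl]acetate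
Product: 33 methyl 2-[(3R,4R,6R)-4,6-diethyl-6-[(1E,4R,5E)-4-ethyl-2-methylocta-1,5-dien-1-yl]-1,2-dioxan-3-yl]acetate
Conditions: MeZnCl, Pd(P(t-Bu)3)2 (5 mol %), THF, rt to 40 °C
Reagents that add atoms: methylzinc chloride, C[Zn]Cl
Why: Negishi methylation of the remaining alkenyl chloride with the bulky-phosphine catalyst proceeds with retention, which puts the methyl group cis to C6 and completes the (1E)-trisubstituted alkene.

Step 18
Reactants: 33 methyl 2-[(3R,4R,6R)-4,6-diethyl-6-[(1E,4R,5E)-4-ethyl-2-methylocta-1,5-dien-1-yl]-1,2-dioxan-3-yl]acetate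
Product: 34 2-[(3R,4R,6R)-4,6-diethyl-6-[(1E,4R,5E)-4-ethyl-2-methylocta-1,5-dien-1-yl]-1,2-dioxan-3-yl]acetic acid
Conditions: LiOH·H2O, THF/H2O (3:1), 0 °C to rt; then 1 M HCl to pH 3
Reagents that add atoms: lithium hydroxide, [Li+].[OH-]
Why: Saponification of the methyl ester at low temperature should be faster than base-induced retro-oxa-Michael opening of the β-peroxy ester, so C3 is not scrambled.

**Compound list**

1 | (S)-1,2-epoxybutane | CC[C@H]1CO1 | starting material
2 | bis(4,4,5,5-tetramethyl-1,3,2-dioxaborolan-2-yl)methane | CC1(C)OB(CB2OC(C)(C)C(C)(C)O2)OC1(C)C | starting material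
3 | lithiated bis(4,4,5,5-tetramethyl-1,3,2-dioxaborolan-2-yl)methane | [Li]C(B1OC(C)(C)C(C)(C)O1)B1OC(C)(C)C(C)(C)O1 | intermediate
4 | (3S)-1,1-bis(4,4,5,5-tetramethyl-1,3,2-dioxaborolan-2-yl)pentan-3-ol | CC[C@H](O)CC(B1OC(C)(C)C(C)(C)O1)B1OC(C)(C)C(C)(C)O1 | intermediate
5 | (3S)-1,1-bis(4,4,5,5-tetramethyl-1,3,2-dioxaborolan-2-yl)pentan-3-yl methanesulfonate | CC[C@H](OS(C)(=O)=O)CC(B1OC(C)(C)C(C)(C)O1)B1OC(C)(C)C(C)(C)O1 | intermediate
6 | 2-[(1R,2R)-2-ethylcyclopropyl]-4,4,5,5-tetramethyl-1,3,2-dioxaborolane (trans) | CC[C@@H]1C[C@H]1B1OC(C)(C)C(C)(C)O1 | intermediate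
7 | (1R,2R)-2-ethylcyclopropan-1-ol (trans) | CC[C@@H]1C[C@H]1O | intermediate
8 | 2-(bromomethyl)but-1-ene | C=C(CC)CBr | starting material
9 | sodium (1R,2R)-2-ethylcyclopropan-1-olate | CC[C@@H]1C[C@H]1[O-].[Na+] | intermediate
10 | (1R,2R)-1-ethyl-2-[(2-methylidenebutyl)oxy]cyclopropane | C=C(CC)CO[C@@H]1C[C@H]1CC | intermediate
11 | carbonyl oxide of 1-{[(1R,2R)-2-ethylcyclopropyl]oxy}butan-2-one | CCC(=[O+][O-])CO[C@@H]1C[C@H]1CC | intermediate
12 | 1-{[(1R,2R)-2-ethylcyclopropyl]oxy}-2-methoxybutan-2-yl hydroperoxide (both ketal epimers) | CCC(OC)(OO)CO[C@@H]1C[C@H]1CC | intermediate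
13 | triethyl[(1-{[(1R,2R)-2-ethylcyclopropyl]oxy}-2-methoxybutan-2-yl)peroxy]silane | CCC(OC)(OO[Si](CC)(CC)CC)CO[C@@H]1C[C@H]1CC | intermediate
14 | silylperoxycarbenium triflate (C6 cation carrying ethyl, OOSiEt3 and the CH2O-cyclopropyl arm) | CCC(=[O+]O[Si](CC)(CC)CC)CO[C@@H]1C[C@H]1CC.[O-]S(=O)(=O)C(F)(F)F | intermediate
15 | tetrahydropyranyl oxocarbenium triflate (O=C3 cation; C4 ethyl and C6 ethyl cis, C6 silylperoxy group trans to the C4 ethyl) | CC[C@@H]1C[C@@](CC)(OO[Si](CC)(CC)CC)C[O+]=C1.[O-]S(=O)(=O)C(F)(F)F | intermediate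
16 | (1R,4S,8R)-1,8-diethyl-2,3,5-trioxabicyclo[2.2.2]octane | CC[C@@]12C[C@@H](CC)[C@@H](OC1)OO2 | intermediate
17 | tert-butyl[(1-methoxyethenyl)oxy]dimethylsilane | COC(=C)O[Si](C)(C)C(C)(C)C | starting material
18 | (4R,6R)-6-{[(tert-butyldimethylsilyl)oxy]methyl}-4,6-diethyl-1,2-dioxan-3-ylium triflate | CC(C)(C)[Si](C)(C)OC[C@@]1(CC)C[C@@H](CC)C=[O+]O1.[O-]S(=O)(=O)C(F)(F)F | intermediate
19 | methyl 2-[(3R,4R,6R)-6-{[(tert-butyldimethylsilyl)oxy]methyl}-4,6-diethyl-1,2-dioxan-3-yl]acetate | CC(C)(C)[Si](C)(C)OC[C@@]1(CC)C[C@@H](CC)[C@@H](CC(=O)OC)OO1 | intermediate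
20 | methyl 2-[(3R,4R,6R)-4,6-diethyl-6-(hydroxymethyl)-1,2-dioxan-3-yl]acetate | OC[C@@]1(CC)C[C@@H](CC)[C@@H](CC(=O)OC)OO1 | intermediate
21 | methyl 2-[(3R,4R,6R)-4,6-diethyl-6-formyl-1,2-dioxan-3-yl]acetate | O=C[C@@]1(CC)C[C@@H](CC)[C@@H](CC(=O)OC)OO1 | intermediate
22 | methyl 2-[(3R,4R,6R)-6-(2,2-dichloroethenyl)-4,6-diethyl-1,2-dioxan-3-yl]acetate | ClC(Cl)=C[C@@]1(CC)C[C@@H](CC)[C@@H](CC(=O)OC)OO1 | intermediate
23 | (E)-hex-3-enoic acid | CC/C=C/CC(=O)O | starting material
24 | (4S)-4-benzyl-1,3-oxazolidin-2-one | O=C1N[C@@H](Cc2ccccc2)CO1 | starting material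
25 | (E)-hex-3-enoic pivalic anhydride | CC/C=C/CC(=O)OC(=O)C(C)(C)C | intermediate
26 | (4S)-4-benzyl-3-[(3E)-hex-3-enoyl]-1,3-oxazolidin-2-one | CC/C=C/CC(=O)N1[C@@H](Cc2ccccc2)COC1=O | intermediate
27 | sodium Z-enolate of 26 | CC/C=C/C=C(\[O-])N1[C@@H](Cc2ccccc2)COC1=O.[Na+] | intermediate
28 | (4S)-4-benzyl-3-[(2S,3E)-2-ethylhex-3-enoyl]-1,3-oxazolidin-2-one | CC/C=C/[C@H](CC)C(=O)N1[C@@H](Cc2ccccc2)COC1=O | intermediate
29 | (2S,3E)-2-ethylhex-3-en-1-ol | CC/C=C/[C@H](CC)CO | intermediate
30 | (2S,3E)-2-ethyl-1-iodohex-3-ene | CC/C=C/[C@H](CC)CI | intermediate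
31 | [(2S,3E)-2-ethylhex-3-en-1-yl]zinc iodide | CC/C=C/[C@H](CC)C[Zn]I | intermediate
32 | methyl 2-[(3R,4R,6R)-6-[(1Z,4R,5E)-2-chloro-4-ethylocta-1,5-dien-1-yl]-4,6-diethyl-1,2-dioxan-3-yl]acetate | CC/C=C/[C@H](CC)C/C(Cl)=C/[C@@]1(CC)C[C@@H](CC)[C@@H](CC(=O)OC)OO1 | intermediate
33 | methyl 2-[(3R,4R,6R)-4,6-diethyl-6-[(1E,4R,5E)-4-ethyl-2-methylocta-1,5-dien-1-yl]-1,2-dioxan-3-yl]acetate | CC/C=C/[C@H](CC)C/C(C)=C/[C@@]1(CC)C[C@@H](CC)[C@@H](CC(=O)OC)OO1 | intermediate
34 | 2-[(3R,4R,6R)-4,6-diethyl-6-[(1E,4R,5E)-4-ethyl-2-methylocta-1,5-dien-1-yl]-1,2-dioxan-3-yl]acetic acid | CC/C=C/[C@H](CC)C/C(C)=C/[C@@]1(CC)C[C@@H](CC)[C@@H](CC(=O)O)OO1 | target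

**Count**

Total steps: 18. Longest linear sequence: 14 steps (steps 1–11 and 16–18); the side-chain iodide 30 takes 4 steps (12–15).

**Steps most likely to fail**

1. Step 8 (the proposed new method).
   - What may go wrong: the peroxycarbenium ion may undergo Criegee-type migration or lose its silyl group before the cyclopropane σ bond reaches it through the short tether. The two faces of the cation may also be poorly discriminated, which would erode the C4/C6 relationship.
   - Fallback (known chemistry only; sets out from 8 and 24, comes back at 20): 24 is N-acylated with butanoyl chloride (n-BuLi, THF, −78 °C) to (4S)-4-benzyl-3-butanoyl-1,3-oxazolidin-2-one F1. Its sodium enolate (NaN(SiMe3)2, −78 °C) is alkylated with 8 to (4S)-4-benzyl-3-[(2R)-2-ethyl-4-methylidenehexanoyl]-1,3-oxazolidin-2-one F2, the auxiliary setting the future C4. LiBH4 gives (2R)-2-ethyl-4-methylidenehexan-1-ol F3, Dess–Martin oxidation gives (2R)-2-ethyl-4-methylidenehexanal F4, and Ph3P=CHCO2Me gives methyl (2E,4R)-4-ethyl-6-methylideneoct-2-enoate F5. mCPBA epoxidises only the electron-rich 1,1-disubstituted alkene to methyl (2E,4R)-4-ethyl-5-(2-ethyloxiran-2-yl)pent-2-enoate F6. Perhydrolysis (ethereal H2O2, cat. H3PMo12O40) opens the epoxide at its tertiary carbon to methyl (2E,4R)-4-ethyl-6-hydroperoxy-6-(hydroxymethyl)oct-2-enoate F7. Et2NH in CF3CH2OH closes the 1,2-dioxane by intramolecular oxa-Michael addition to give 20. This sequence has no control at C6 and C3, so 20 would have to be separated from its isomers by HPLC.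

2. Step 9.
   - What may go wrong: the ketene acetal may attack the dioxanyl cation on the face anti to the departing bridge oxygen (wrong configuration at C3). The Lewis acid may also ionise the peroxide C3–O bond instead of the ether C3–O bond, which would open the dioxane ring and not the tetrahydropyran ring.
   - Fallback (sets out from 16, comes back at 20): the acetate unit is delivered from the C7 arm itself. Acid methanolysis of 16 (camphorsulfonic acid, MeOH, 0 °C) gives [(4R,6R)-4,6-diethyl-3-methoxy-1,2-dioxan-6-yl]methanol F8, and Ac2O/pyridine gives [(4R,6R)-4,6-diethyl-3-methoxy-1,2-dioxan-6-yl]methyl acetate F9. LiN(SiMe3)2 and t-BuMe2SiCl (THF, −78 °C) convert the acetate into its silyl ketene acetal F10. t-BuMe2SiOTf (CH2Cl2, −78 °C) then ionises the anomeric methoxy group, so the tethered ketene acetal can reach C3 only from the face that carries the C6 CH2O arm, giving the bridged lactone 1,10-diethyl-3,7,8-trioxabicyclo[4.2.2]decan-4-one F11. NaOMe in MeOH (0 °C) opens the lactone to 20.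

3. Step 16.
   - What may go wrong: slow oxidative addition at the hindered dichloroalkene, double alkylation, or reductive cleavage of the O–O bond by zerovalent palladium or the organozinc. The same hazards apply to step 17.
   - Fallback (sets out from 21 and 30, comes back at 33; bypasses steps 11, 16 and 17): the alkene is made by olefination instead of cross-coupling. Purchased 5-(ethylsulfonyl)-1-phenyl-1H-tetrazole is lithiated (LiN(SiMe3)2, THF, −78 °C) and alkylated with 30 to 5-{[(4R,5E)-4-ethyloct-5-en-2-yl]sulfonyl}-1-phenyl-1H-tetrazole F12. Julia–Kocienski olefination of 21 with F12 (KN(SiMe3)2, DME, −60 °C) gives 33 together with its (1Z) isomer, to be separated on AgNO3-impregnated silica.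

**Further compounds**

F1 | step 8 | (4S)-4-benzyl-3-butanoyl-1,3-oxazolidin-2-one | CCCC(=O)N1[C@@H](Cc2ccccc2)COC1=O
F2 | step 8 | (4S)-4-benzyl-3-[(2R)-2-ethyl-4-methylidenehexanoyl]-1,3-oxazolidin-2-one | C=C(CC)C[C@@H](CC)C(=O)N1[C@@H](Cc2ccccc2)COC1=O
F3 | step 8 | (2R)-2-ethyl-4-methylidenehexan-1-ol | C=C(CC)C[C@@H](CC)CO
F4 | step 8 | (2R)-2-ethyl-4-methylidenehexanal | C=C(CC)C[C@@H](CC)C=O
F5 | step 8 | methyl (2E,4R)-4-ethyl-6-methylideneoct-2-enoate | C=C(CC)C[C@@H](CC)/C=C/C(=O)OC
F6 | step 8 | methyl (2E,4R)-4-ethyl-5-(2-ethyloxiran-2-yl)pent-2-enoate (both epoxide epimers) | CCC1(C[C@@H](CC)/C=C/C(=O)OC)CO1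
F7 | step 8 | methyl (2E,4R)-4-ethyl-6-hydroperoxy-6-(hydroxymethyl)oct-2-enoate (both C6 epimers) | CCC(CO)(OO)C[C@@H](CC)/C=C/C(=O)OC
F8 | step 9 | [(4R,6R)-4,6-diethyl-3-methoxy-1,2-dioxan-6-yl]methanol (both C3 anomers) | COC1OO[C@@](CC)(CO)C[C@H]1CC
F9 | step 9 | [(4R,6R)-4,6-diethyl-3-methoxy-1,2-dioxan-6-yl]methyl acetate | COC1OO[C@@](CC)(COC(C)=O)C[C@H]1CC
F10 | step 9 | tert-butyldimethylsilyl ketene acetal of F9 | COC1OO[C@@](CC)(COC(=C)O[Si](C)(C)C(C)(C)C)C[C@H]1CC
F11 | step 9 | 1,10-diethyl-3,7,8-trioxabicyclo[4.2.2]decan-4-one (bridged lactone, C3 CH2 and C6 CH2O on the same face) | O=C1C[C@H]2OO[C@@](CC)(CO1)C[C@H]2CC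
F12 | step 16 | 5-{[(4R,5E)-4-ethyloct-5-en-2-yl]sulfonyl}-1-phenyl-1H-tetrazole (both C2 epimers) | CC/C=C/[C@H](CC)CC(C)S(=O)(=O)c1nnnn1-c1ccccc1
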